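**Plan**

- Locants: ring A = cyclopentane C4H–C5H(OAc)–C6H2–C7(CH3)(OH)–C8H; ring B = cyclobutane C3(CH3)–C4–C8–C9(O); ring C = C1H(O‑tigloyl)–C2H2–C3–C9–C13; ring D = butenolide C9–O–C11(=O)–C12(CH2OAc)=C13; "top" = the cyclobutane face carrying 3‑CH3, 9‑O, H‑4 and H‑8.
- Retrosynthesis: remove the esters; cut ring D at C12=C13 and O–C11 (aldol/lactonization on a C13 ketone); trace C5–OAc to C5–acetyl (Baeyer–Villiger) and this to a Wolff shift, so ring A is carried as a cyclohexanone A′ with one extra carbon Cx between C4 and C5; cut the cyclobutane at C3–C4 and C8–C9 ([2+2] of a 3‑methoxycyclohexenone with a cyclotene‑derived silyl enol ether).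
- Forward order: ring C (cyclotene) → [2+2] gives ring B fused to six‑membered A′ → methoxide loss to a C4=C8 cyclobutene‑enone and OH‑directed hydrogenation set the contra‑steric cis‑syn‑cis fusion → contraction A′ → A → ring D → esters.
- Feature used: C5 carries an exocyclic oxygen and lies between the cyclobutane CH (C4) and a CH2. A 1,2‑shift of C4 in the 5‑diazo‑Cx‑ketone leaves an acyl carbon on C5 (later the acetate) and removes the only epimerizable ring‑fusion position. The cyclobutene‑enone that fixes C4/C8 is far less strained in the six‑membered series.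
- Stereochemistry: one CBS‑derived carbinol (C13, later oxidized away) steers the photocycloaddition (C3, C9); C4/C8 come from directed H2 delivery; C5 from exo equilibration plus stereoretentive Baeyer–Villiger; C7 and C1 from convex‑face oxygenation.

Key step: step 11

Remark: the (R)‑CBS catalyst is assigned by the usual model with the substituted alkene arm as the large group; methyl 3‑(tert‑butyldimethylsilyloxy)propanoate and tigloyl chloride are taken as purchasable.

**Route**

Step 1
Reactants: 1 cyclotene (2‑hydroxy‑3‑methylcyclopent‑2‑en‑1‑one)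
Product: 2 3‑methyl‑2‑(triethylsilyloxy)cyclopent‑2‑en‑1‑one
Conditions: TESCl, Et3N, DMAP (cat.), CH2Cl2, 0 °C
Reagents that add atoms: chlorotriethylsilane, CC[Si](Cl)(CC)CC
Why: O‑silylation of the diosphenol enol (silyl ether formation) masks the acidic OH and fixes the C9=C3 enol ether that becomes one cyclobutane edge.

Step 2
Reactants: 2 3‑methyl‑2‑(triethylsilyloxy)cyclopent‑2‑en‑1‑one
Product: 3 (S)‑3‑methyl‑2‑(triethylsilyloxy)cyclopent‑2‑en‑1‑ol
Conditions: (R)‑Me‑CBS (10 mol %), BH3·SMe2, THF, −30 °C; MeOH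
Reagents that add atoms: none
Why: Corey–Bakshi–Shibata reduction of an α‑substituted cyclic enone, for which the (R)‑catalyst should deliver hydride to give the (S)‑carbinol at C13, the only stereocentre set by a chiral reagent.

Step 3
Reactants: 3 (S)‑3‑methyl‑2‑(triethylsilyloxy)cyclopent‑2‑en‑1‑ol
Product: 4 (S)‑1‑(tert‑butyldimethylsilyloxy)‑3‑methyl‑2‑(triethylsilyloxy)cyclopent‑2‑ene
Conditions: TBSCl, imidazole, DMF, 0 °C → rt
Reagents that add atoms: tert‑butylchlorodimethylsilane, CC(C)(C)[Si](C)(C)Cl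
Why: silyl ether formation stops silyl migration onto the free carbinol and makes the C13 substituent a bulky facial shield.

Step 4
Reactants: 5 3,4‑dimethoxyphenol
Product: 6 3,4,4‑trimethoxycyclohexa‑2,5‑dien‑1‑one
Conditions: PhI(OAc)2, MeOH, 0 °C
Reagents that add atoms: methanol, CO
Why: hypervalent‑iodine oxidative dearomatization of a p‑alkoxyphenol in methanol gives the quinone monoketal with a regiodefined vinylogous ester.

Step 5
Reactants: 6 3,4,4‑trimethoxycyclohexa‑2,5‑dien‑1‑one
Product: 7 3,4,4‑trimethoxycyclohex‑2‑en‑1‑one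
Conditions: H2 (1 atm), RhCl(PPh3)3 (cat.), benzene, rt
Reagents that add atoms: none
Why: homogeneous hydrogenation with Wilkinson's catalyst should reduce the unhindered disubstituted enone alkene and leave the trisubstituted vinylogous ester and the allylic ketal intact.

Step 6
Reactants: 4 (S)‑1‑(tert‑butyldimethylsilyloxy)‑3‑methyl‑2‑(triethylsilyloxy)cyclopent‑2‑ene, 7 3,4,4‑trimethoxycyclohex‑2‑en‑1‑one
Product: 9 cyclobutene‑enone (C4=C8, Cx=O, 7,7‑dimethoxy, 9‑OTES, 13‑OTBS), via photoadduct 8 (not isolated)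
Conditions: hν (λ > 290 nm, Pyrex), 4 (3 equiv), MeCN, −20 °C; then KOtBu, THF, 0 °C
Reagents that add atoms: none
Why: enone–alkene [2+2] photocycloaddition of a vinylogous ester with an enol ether (head‑to‑tail, O‑bearing C9 to the β‑carbon C8) on the alkene face anti to the C13 silyloxy group sets C3 and C9, and E1cB loss of methoxide then erases the unselective C4/C8 centres as a cyclobutene‑enone.

Step 7
Reactants: 9 cyclobutene‑enone bis‑silyl ether
Product: 10 cyclobutene‑enone 9,13‑cis‑diol
Conditions: TBAF, THF, 0 °C → rt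
Reagents that add atoms: none
Why: fluoride desilylation frees the tertiary allylic 9‑OH and the 13‑OH, both on the top side, as directing groups; the γ‑hydroxy enone has no retro‑aldol pathway.

Step 8
Reactants: 10 cyclobutene‑enone 9,13‑cis‑diol
Product: 11 cis‑syn‑cis tricyclic ketone diol (H‑4 and H‑8 on the top face)
Conditions: H2 (1 atm), [Ir(cod)(PCy3)(py)]PF6 (10 mol %), CH2Cl2, rt
Reagents that add atoms: none
Why: hydroxyl‑directed hydrogenation with the cationic iridium catalyst should deliver both hydrogens to the tetrasubstituted enone from the face of the 9‑OH, which places ring A′ under the cyclobutane on the side of ring C and so sets C4 and C8.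

Step 9
Reactants: 11 cis‑syn‑cis tricyclic ketone diol
Product: 12 9,13‑acetonide of 11
Conditions: 2‑methoxypropene, PPTS (cat.), CH2Cl2, 0 °C
Reagents that add atoms: 2‑methoxypropene, COC(C)=C
Why: acetonide formation on the cis‑1,2‑diol protects both hydroxyls for the base steps and prevents retro‑aldol opening of the cyclobutanol once C7 becomes a ketone.

Step 10
Reactants: 12 acetonide ketone
Product: 14 5‑diazo ketone, via trifluoroacetyl ketone 13 (not isolated)
Conditions: LiHMDS, THF, −78 °C; CF3CO2CH2CF3; then MsN3, Et3N, H2O, MeCN, rt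
Reagents that add atoms: methanesulfonyl azide, CS(=O)(=O)N=[N+]=[N-]; 2,2,2‑trifluoroethyl trifluoroacetate (atoms kept only in 13), FC(F)(F)COC(=O)C(F)(F)F
Why: detrifluoroacetylative diazo transfer places the diazo group at the kinetically enolized CH2 (C5) and not at the ring‑fusion CH (C4).

Step 11
Reactants: 14 5‑diazo ketone
Product: 16 ring‑contracted Weinreb amide (C5 acyl endo), via ketene 15 (not isolated)
Conditions: hν (300 nm), MeNH(OMe) (5 equiv), THF, 0 °C
Reagents that add atoms: N,O‑dimethylhydroxylamine, CNOC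
Why: Irradiation expels N2 from the s‑cis‑locked 2‑diazocyclohexanone while the C4–Cx bond migrates to the diazo carbon C5 (Wolff rearrangement), giving bicyclo[3.2.0] ketene 15 with Cx now exocyclic on C5, and the amine traps the ketene as the amide. The closest known reaction type is the photochemical Wolff ring contraction of 2‑diazocycloalkanones used to reach strained bicycles. No ring is closed in the usual sense: six‑membered ring A′ contracts to cyclopentane A by a suprafacial 1,2‑alkyl shift with retention at the migrating cyclobutane carbon C4, which thereby stops being α to a carbonyl, so the cis‑syn‑cis fusion from step 8 is locked. The one new stereocentre, C5, forms on C‑protonation of the amide enol, expected from the open exo face (acyl endo), and its sense is immaterial because step 12 equilibrates it. The step needs site selectivity (diazo at C5, secured in step 10) and rearrangement rather than C–H insertion or 1,2‑H shift of a free carbene (favoured by the cyclic Z geometry, which supports the concerted path).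

Step 12
Reactants: 16 ring‑contracted Weinreb amide
Product: 18 exo‑5‑acetyl compound, via endo methyl ketone 17 (not isolated)
Conditions: MeMgBr, THF, 0 °C; then NaOMe (cat.), MeOH, rt
Reagents that add atoms: methylmagnesium bromide, C[Mg]Br
Why: Weinreb ketone synthesis followed by base equilibration of the α‑centre should place the acetyl group on the convex exo face of C5, away from ring C.

Step 13
Reactants: 18 exo‑5‑acetyl compound
Product: 19 5‑exo‑acetate
Conditions: mCPBA, NaHCO3, CH2Cl2, rt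
Reagents that add atoms: 3‑chloroperoxybenzoic acid, OOC(=O)c1cccc(Cl)c1
Why: Baeyer–Villiger oxidation, in which the secondary ring carbon migrates in preference to methyl with retention, turns the exo acetyl group into the exo C5 acetate of the target.

Step 14
Reactants: 19 5‑exo‑acetate
Product: 20 7‑ketone
Conditions: PPTS, acetone/H2O, rt
Reagents that add atoms: water, O
Why: mild acid hydrolysis (transketalization) cleaves the acyclic dimethyl ketal while acetone preserves the acetonide, so the C7 ketone is never present beside a free 9‑OH.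

Step 15
Reactants: 20 7‑ketone
Product: 21 7‑methylene compound
Conditions: Zn, CH2Br2, TiCl4, THF/CH2Cl2, 0 °C → rt
Reagents that add atoms: dibromomethane, BrCBr
Why: Lombardo methylenation is non‑basic, so the β‑acetoxy and β‑alkoxy ketone is olefinated without E1cB elimination and the ester is untouched.

Step 16
Reactants: 21 7‑methylene compound
Product: 22 9,13‑diol
Conditions: 80% aq. AcOH, 45 °C
Reagents that add atoms: none
Why: acid hydrolysis of the acetonide; any drift of the exocyclic alkene into the ring would be harmless because both isomers give the same C7 radical in step 22.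

Step 17
Reactants: 22 9,13‑diol
Product: 23 9‑hydroxy‑13‑ketone
Conditions: SO3·pyridine, DMSO, iPr2NEt, CH2Cl2, 0 °C
Reagents that add atoms: none
Why: Parikh–Doering oxidation takes the secondary 13‑OH to the ketone without cleaving the vicinal diol, and removes the sacrificial stereocentre.

Step 18
Reactants: 23 9‑hydroxy‑13‑ketone
Product: 24 1,9‑dihydroxy‑13‑ketone
Conditions: KHMDS (2.2 equiv), THF, −78 °C; 2‑(phenylsulfonyl)‑3‑phenyloxaziridine
Reagents that add atoms: 2‑(phenylsulfonyl)‑3‑phenyloxaziridine, O=S(=O)(N1OC1c1ccccc1)c1ccccc1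
Why: enolate hydroxylation with the Davis oxaziridine can occur only at C1 and should come from the convex face of ring C, away from the cyclobutane and ring A, which sets C1.

Step 19
Reactants: 24 1,9‑dihydroxy‑13‑ketone
Product: 25 1‑OTBS ketone
Conditions: TBSCl, imidazole, DMF, rt
Reagents that add atoms: tert‑butylchlorodimethylsilane, CC(C)(C)[Si](C)(C)Cl
Why: selective silylation of the secondary 1‑OH leaves the hindered tertiary 9‑OH free as the only lactonizing oxygen.

Step 20
Reactants: 25 1‑OTBS ketone, 26 methyl 3‑(tert‑butyldimethylsilyloxy)propanoate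
Product: 28 13‑hydroxy γ‑lactone (C12 epimers), via aldol adduct 27 (not isolated)
Conditions: 26, LDA, THF, −78 °C; add 25; −78 → 0 °C
Reagents that add atoms: none
Why: ester‑enolate aldol addition to the C13 ketone followed by lactonization through the 9‑alkoxide, where only the adduct with C12 cis to the 9‑oxygen can close the cis‑fused lactone and the other reverts by retro‑aldol.

Step 21
Reactants: 28 13‑hydroxy γ‑lactone
Product: 30 butenolide (1‑OTBS, 12‑CH2OTBS, 7‑methylene), via trifluoroacetate 29 (not isolated)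
Conditions: TFAA, pyridine, DMAP (cat.), CH2Cl2, 0 °C; then DBU, rt
Reagents that add atoms: trifluoroacetic anhydride (atoms kept only in 29), O=C(OC(=O)C(F)(F)F)C(F)(F)F
Why: acylation of the tertiary β‑hydroxyl and E1cB elimination through the acidic C12–H give the conjugated tetrasubstituted butenolide and remove the C12/C13 epimer issue.

Step 22
Reactants: 30 butenolide
Product: 31 C7 tertiary alcohol
Conditions: Co(acac)2 (20 mol %), PhSiH3, O2 (1 atm), THF, rt
Reagents that add atoms: dioxygen, O=O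
Why: Mukaiyama hydration (metal‑hydride H‑atom transfer) is Markovnikov at the 1,1‑disubstituted alkene and spares the hindered tetrasubstituted butenolide, and O2 should trap the C7 radical from the convex exo face to give 7‑OH exo and 7‑CH3 endo.

Step 23
Reactants: 31 C7 tertiary alcohol
Product: 32 triol (1‑OH, 12‑CH2OH, 7‑OH)
Conditions: HF·pyridine, pyridine, THF, 0 °C → rt
Reagents that add atoms: none
Why: buffered fluoride desilylation removes both TBS ethers without touching the acetate or lactone; the 1‑OH is trans to C11 across C12=C13, so translactonization is not possible.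

Step 24
Reactants: 32 triol
Product: 33 primary monoacetate
Conditions: Ac2O (1.1 equiv), 2,4,6‑collidine, CH2Cl2, −20 °C
Reagents that add atoms: acetic anhydride, CC(=O)OC(C)=O
Why: kinetically selective acetylation of the primary allylic alcohol over the hindered secondary 1‑OH and the tertiary 7‑OH.

Step 25
Reactants: 33 primary monoacetate, 34 tigloyl chloride ((E)‑2‑methylbut‑2‑enoyl chloride)
Product: 35 target CNP0210373.1
Conditions: 34, DMAP, pyridine, CH2Cl2, 0 °C → rt
Reagents that add atoms: none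
Why: DMAP‑catalysed acylation of the remaining secondary alcohol with the configurationally stable (E)‑acid chloride installs the tiglate, the tertiary 7‑OH being too hindered to react.

**Compound list**

1 | cyclotene (2‑hydroxy‑3‑methylcyclopent‑2‑en‑1‑one) | CC1=C(O)C(=O)CC1 | starting material
2 | 3‑methyl‑2‑(triethylsilyloxy)cyclopent‑2‑en‑1‑one | CC1=C(O[Si](CC)(CC)CC)C(=O)CC1 | intermediate
3 | (S)‑3‑methyl‑2‑(triethylsilyloxy)cyclopent‑2‑en‑1‑ol | CC1=C(O[Si](CC)(CC)CC)[C@@H](O)CC1 | intermediate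
4 | (S)‑1‑(tert‑butyldimethylsilyloxy)‑3‑methyl‑2‑(triethylsilyloxy)cyclopent‑2‑ene | CC1=C(O[Si](CC)(CC)CC)[C@@H](O[Si](C)(C)C(C)(C)C)CC1 | intermediate
5 | 3,4‑dimethoxyphenol | COc1ccc(O)cc1OC | starting material
6 | 3,4,4‑trimethoxycyclohexa‑2,5‑dien‑1‑one | COC1=CC(=O)C=CC1(OC)OC | intermediate
7 | 3,4,4‑trimethoxycyclohex‑2‑en‑1‑one | COC1=CC(=O)CCC1(OC)OC | intermediate
8 | photoadduct: tricyclic β‑methoxy ketone, 8‑OMe, C3/C9/C13 as in 9, C4/C8 ring‑fusion isomers left undefined | C1C[C@]2(C)C3C(=O)CCC(OC)(OC)C3(OC)[C@]2(O[Si](CC)(CC)CC)[C@H]1O[Si](C)(C)C(C)(C)C | intermediate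
9 | cyclobutene‑enone, C4=C8, Cx=O, 7,7‑dimethoxy, 9‑OTES, 13‑OTBS (both O on the top side) | C1C[C@]2(C)C3=C(C(OC)(OC)CCC3=O)[C@]2(O[Si](CC)(CC)CC)[C@H]1O[Si](C)(C)C(C)(C)C | intermediate
10 | cyclobutene‑enone 9,13‑cis‑diol | C1C[C@]2(C)C3=C(C(OC)(OC)CCC3=O)[C@]2(O)[C@H]1O | intermediate
11 | cis‑syn‑cis tricyclic Cx‑ketone, 7,7‑dimethoxy, 9,13‑diol, H‑4/H‑8 cis to 3‑CH3 and 9‑OH | C1C[C@]2(C)[C@@H]3C(=O)CCC(OC)(OC)[C@@H]3[C@]2(O)[C@H]1O | intermediate
12 | 9,13‑acetonide of 11 | C1C[C@]2(C)[C@@H]3C(=O)CCC(OC)(OC)[C@@H]3[C@]2(OC(C)(C)O4)[C@H]14 | intermediate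
13 | 5‑trifluoroacetyl derivative of 12 (C5 undefined, enolized) | C1C[C@]2(C)[C@@H]3C(=O)C(C(=O)C(F)(F)F)CC(OC)(OC)[C@@H]3[C@]2(OC(C)(C)O4)[C@H]14 | intermediate
14 | 5‑diazo‑Cx‑ketone | C1C[C@]2(C)[C@@H]3C(=O)C(=[N+]=[N-])CC(OC)(OC)[C@@H]3[C@]2(OC(C)(C)O4)[C@H]14 | intermediate
15 | ring‑contracted ketene (C5=C=O) | C1C[C@]2(C)[C@@H]3C(=C=O)CC(OC)(OC)[C@@H]3[C@]2(OC(C)(C)O4)[C@H]14 | intermediate
16 | C5 N‑methoxy‑N‑methylamide, acyl endo | C1C[C@]2(C)[C@@H]3[C@H](C(=O)N(C)OC)CC(OC)(OC)[C@@H]3[C@]2(OC(C)(C)O4)[C@H]14 | intermediate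
17 | C5 acetyl, endo | C1C[C@]2(C)[C@@H]3[C@H](C(C)=O)CC(OC)(OC)[C@@H]3[C@]2(OC(C)(C)O4)[C@H]14 | intermediate
18 | C5 acetyl, exo | C1C[C@]2(C)[C@@H]3[C@@H](C(C)=O)CC(OC)(OC)[C@@H]3[C@]2(OC(C)(C)O4)[C@H]14 | intermediate
19 | C5 exo‑acetate, 7,7‑dimethoxy, acetonide | C1C[C@]2(C)[C@@H]3[C@@H](OC(C)=O)CC(OC)(OC)[C@@H]3[C@]2(OC(C)(C)O4)[C@H]14 | intermediate
20 | 7‑ketone | C1C[C@]2(C)[C@@H]3[C@@H](OC(C)=O)CC(=O)[C@@H]3[C@]2(OC(C)(C)O4)[C@H]14 | intermediate
21 | 7‑methylene compound | C1C[C@]2(C)[C@@H]3[C@@H](OC(C)=O)CC(=C)[C@@H]3[C@]2(OC(C)(C)O4)[C@H]14 | intermediate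
22 | 7‑methylene 9,13‑diol | C1C[C@]2(C)[C@@H]3[C@@H](OC(C)=O)CC(=C)[C@@H]3[C@]2(O)[C@H]1O | intermediate
23 | 9‑hydroxy‑13‑ketone | C1C[C@]2(C)[C@@H]3[C@@H](OC(C)=O)CC(=C)[C@@H]3[C@]2(O)C1=O | intermediate
24 | 1,9‑dihydroxy‑13‑ketone (1‑OH cis to 3‑CH3 and 9‑OH) | O[C@H]1C[C@]2(C)[C@@H]3[C@@H](OC(C)=O)CC(=C)[C@@H]3[C@]2(O)C1=O | intermediate
25 | 1‑OTBS‑9‑hydroxy‑13‑ketone | CC(C)(C)[Si](C)(C)O[C@H]1C[C@]2(C)[C@@H]3[C@@H](OC(C)=O)CC(=C)[C@@H]3[C@]2(O)C1=O | intermediate
26 | methyl 3‑(tert‑butyldimethylsilyloxy)propanoate | COC(=O)CCO[Si](C)(C)C(C)(C)C | starting material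
27 | aldol adduct (13‑OH toward the cyclobutane side, C12 undefined) | CC(C)(C)[Si](C)(C)O[C@H]1C[C@]2(C)[C@@H]3[C@@H](OC(C)=O)CC(=C)[C@@H]3[C@]2(O)[C@@]1(O)C(CO[Si](C)(C)C(C)(C)C)C(=O)OC | intermediate
28 | 13‑hydroxy γ‑lactone (C12 undefined) | CC(C)(C)[Si](C)(C)O[C@H]1C[C@]2(C)[C@@H]3[C@@H](OC(C)=O)CC(=C)[C@@H]3[C@@]23OC(=O)C(CO[Si](C)(C)C(C)(C)C)[C@@]13O | intermediate
29 | 13‑trifluoroacetate of 28 | CC(C)(C)[Si](C)(C)O[C@H]1C[C@]2(C)[C@@H]3[C@@H](OC(C)=O)CC(=C)[C@@H]3[C@@]23OC(=O)C(CO[Si](C)(C)C(C)(C)C)[C@@]13OC(=O)C(F)(F)F | intermediate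
30 | butenolide, 1‑OTBS, 12‑CH2OTBS, 7‑methylene | CC(C)(C)[Si](C)(C)O[C@H]1C[C@]2(C)[C@@H]3[C@@H](OC(C)=O)CC(=C)[C@@H]3[C@@]23OC(=O)C(CO[Si](C)(C)C(C)(C)C)=C13 | intermediate
31 | butenolide with C7(OH exo)(CH3 endo) | CC(C)(C)[Si](C)(C)O[C@H]1C[C@]2(C)[C@@H]3[C@@H](OC(C)=O)C[C@@](C)(O)[C@@H]3[C@@]23OC(=O)C(CO[Si](C)(C)C(C)(C)C)=C13 | intermediate
32 | triol (1‑OH, 12‑CH2OH, 7‑OH) | O[C@H]1C[C@]2(C)[C@@H]3[C@@H](OC(C)=O)C[C@@](C)(O)[C@@H]3[C@@]23OC(=O)C(CO)=C13 | intermediate
33 | primary monoacetate (1‑OH, 7‑OH free) | O[C@H]1C[C@]2(C)[C@@H]3[C@@H](OC(C)=O)C[C@@](C)(O)[C@@H]3[C@@]23OC(=O)C(COC(C)=O)=C13 | intermediate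
34 | tigloyl chloride ((E)‑2‑methylbut‑2‑enoyl chloride) | C/C=C(\C)C(Cl)=O | starting material
35 | CNP0210373.1 | C/C=C(\C)C(=O)O[C@H]1C[C@]2(C)[C@@H]3[C@@H](OC(C)=O)C[C@@](C)(O)[C@@H]3[C@@]23OC(=O)C(COC(C)=O)=C13 | target

**Count and risks**

Total steps: 25. Longest linear sequence: 23 (steps 1–3 and 6–25).

Step 6. The bimolecular capture of the triplet vinylogous ester by a tetrasubstituted alkene at a fully substituted β‑carbon may be too slow, head‑to‑head addition may compete, or methoxide loss may stall. Fallback: irradiate 4 with commercial 4,4‑dimethoxycyclohex‑2‑en‑1‑one F1, whose β‑carbon is unsubstituted, to give photoadduct F2. Convert F2 under equilibrating conditions (TMSOTf, Et3N, CH2Cl2, rt) into the more substituted ring‑fusion trimethylsilyl enol ether F3. Dehydrogenate F3 with Pd(OAc)2 in MeCN (Saegusa–Ito oxidation); the only β‑hydrogen available to palladium is H‑8, so the same cyclobutene‑enone 9 results and the route continues from there.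

Step 8. Hydrogen may be delivered to the ring‑C face, or the strained tetrasubstituted enone may not be reduced. Fallback: silylate diol 10 with 1,1,3,3‑tetramethyldisilazane to the bis(dimethylsilyl) ether F4. Trigger intramolecular conjugate hydrosilylation (Pt(0) or catalytic fluoride), in which hydride passes from the silicon on the 9‑oxygen to the top face of C8 and gives the cyclic silyl enol ether F5. Cleave the silicon groups with K2CO3/MeOH, which protonates C4 on the open top face and returns 11.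

Step 20. Retro‑aldol reversal, proton transfer from the hindered ketone, or β‑elimination of the silyloxy ester enolate may prevail before lactonization. Fallback: esterify the tertiary 9‑OH of 25 with 3‑(tert‑butyldimethylsilyloxy)‑2‑(diethoxyphosphoryl)propanoic acid F6 (2,4,6‑trichlorobenzoyl chloride, Et3N, DMAP, toluene) to give phosphonate ester F7. Close ring D by an intramolecular Horner–Wadsworth–Emmons reaction (LiCl, DBU, MeCN), which forms C12=C13 directly and rejoins the route at butenolide 30.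

**Further compounds**

F1 | step 6 | 4,4‑dimethoxycyclohex‑2‑en‑1‑one (purchased) | COC1(OC)CCC(=O)C=C1
F2 | step 6 | photoadduct of 4 and F1 (C4/C8 undefined) | C1C[C@]2(C)C3C(=O)CCC(OC)(OC)C3[C@]2(O[Si](CC)(CC)CC)[C@H]1O[Si](C)(C)C(C)(C)C
F3 | step 6 | ring‑fusion trimethylsilyl enol ether of F2 (C8 undefined) | C1C[C@]2(C)C3=C(O[Si](C)(C)C)CCC(OC)(OC)C3[C@]2(O[Si](CC)(CC)CC)[C@H]1O[Si](C)(C)C(C)(C)C
F4 | step 8 | 9,13‑bis(dimethylsilyl) ether of 10 | C1C[C@]2(C)C3=C(C(OC)(OC)CCC3=O)[C@]2(O[SiH](C)C)[C@H]1O[SiH](C)C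
F5 | step 8 | cyclic silyl enol ether after hydride delivery to C8 | C1C[C@]2(C)C3=C(O[Si](C)(C)O4)CCC(OC)(OC)[C@@H]3[C@]24[C@H]1O[SiH](C)C
F6 | step 20 | 3‑(tert‑butyldimethylsilyloxy)‑2‑(diethoxyphosphoryl)propanoic acid | CCOP(=O)(OCC)C(CO[Si](C)(C)C(C)(C)C)C(O)=O
F7 | step 20 | 9‑O‑phosphonoacyl ester of 25 | CC(C)(C)[Si](C)(C)O[C@H]1C[C@]2(C)[C@@H]3[C@@H](OC(C)=O)CC(=C)[C@@H]3[C@]2(OC(=O)C(CO[Si](C)(C)C(C)(C)C)P(=O)(OCC)OCC)C1=O
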